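## Plan

1. Numbering: C1 is the lactone carbonyl, C2=C3 the ring olefin, C5 the ring carbinol, C7, C9 and C11 the chain carbinols, C12–C20 the nonyl tail. The ring O–C1(=O)–C2=C3–C4–C5 is a cis-enoate whose ester oxygen is the C5 oxygen of its own chain, so C1 can be put in last as CO between a Z-configured C2–I bond and O5.
2. Retrosynthesis: cut C1–O5 and C1–C2 (CO), then C4–C5 (allenylboronate), C6–C7 (allylborane) and C8–C9 (acetate enolate), which leaves methyl 3-oxododecanoate (C9–C20).
3. Forward: the chain grows from the nonyl end towards the ring (C8–C9, then C6–C7, then C4–C5). The terminal alkyne is turned into a Z-iodoalkene, the only ring closes in the carbonylation, and one acidic step removes both protecting groups.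
4. Stereochemistry: C11 by catalyst-controlled keto ester hydrogenation, C9 by 1,3-syn reduction relayed from C11, C7 by reagent-controlled allylboration, C5 by catalyst-controlled allenylboration. The Z olefin comes from syn hydrogen transfer by diimide and is retained through the palladium cycle.

Key step: step 12

Assumption: the target is taken exactly as drawn, (5S,7S,9R,11R) in this numbering (C9/C11 syn, C7/C9 anti, C5/C7 anti); methyl 3-oxododecanoate, the pentane solution of (+)-B-allyldiisopinocampheylborane and allenylboronic acid pinacol ester are treated as catalogue chemicals.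

## Route

Step 1
Reactants: 1 methyl 3-oxododecanoate
Product: 2 methyl (3R)-3-hydroxydodecanoate
Conditions: H2 (10 bar), RuCl2[(R)-BINAP] (0.5 mol %), MeOH, 50 °C
Reagents that add atoms: none
Why: Noyori asymmetric hydrogenation: the β-keto ester chelates ruthenium through both carbonyls and the (R)-BINAP ligand directs hydride to the ketone face that gives the (3R)-alcohol, which sets C11 under catalyst control in the sense established for methyl acetoacetate and its long-chain homologues.

Step 2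
Reactants: 2 methyl (3R)-3-hydroxydodecanoate; 3 tert-butyl acetate
Product: 5 tert-butyl (5R)-5-hydroxy-3-oxotetradecanoate, via lithium enolate of tert-butyl acetate 4 (not isolated)
Conditions: 3 (3.5 equiv), LiN(i-Pr)2 (3.5 equiv), THF, −78 °C; add 2, −78 → −30 °C; AcOH quench
Reagents that add atoms: tert-butyl acetate (3), CC(=O)OC(C)(C)C
Why: Crossed Claisen condensation: the excess lithium enolate first deprotonates the hydroxyl of 2 and then acylates at the methyl ester, and the β-keto ester is shielded from further attack as its enolate, as in the same condensation on unprotected 3-hydroxy esters used for statin side chains.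

Step 3
Reactants: 5 tert-butyl (5R)-5-hydroxy-3-oxotetradecanoate
Product: 8 tert-butyl (3R,5R)-3,5-dihydroxytetradecanoate, via diethylboron chelate 6 (not isolated), via sodium dioxaborinane ate complex 7 (not isolated)
Conditions: Et2BOMe (1.1 equiv), THF/MeOH (4:1), −78 °C; NaBH4; then H2O2, pH 7 buffer, 0 °C
Reagents that add atoms: none
Why: Narasaka–Prasad reduction: the boron chelate fixes the hydroxy ketone in a half-chair and borohydride attacks axially from outside, so C9 is set 1,3-syn to C11 by substrate control.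

Step 4
Reactants: 8 tert-butyl (3R,5R)-3,5-dihydroxytetradecanoate
Product: 9 tert-butyl 2-[(4R,6R)-2,2-dimethyl-6-nonyl-1,3-dioxan-4-yl]acetate
Conditions: Me2C(OMe)2, PPTS (cat.), CH2Cl2, rt
Reagents that add atoms: 2,2-dimethoxypropane, COC(C)(C)OC
Why: Acid-catalysed ketal exchange (acetonide formation) is driven by loss of methanol and gives the chair 1,3-dioxane with both ring substituents equatorial, as expected for a syn-1,3-diol.

Step 5
Reactants: 9 tert-butyl 2-[(4R,6R)-2,2-dimethyl-6-nonyl-1,3-dioxan-4-yl]acetate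
Product: 11 2-[(4R,6R)-2,2-dimethyl-6-nonyl-1,3-dioxan-4-yl]acetaldehyde, via aluminium hemiacetal 10 (not isolated)
Conditions: i-Bu2AlH (1.1 equiv), CH2Cl2, −78 °C; aq. KNaC4H4O6 work-up
Reagents that add atoms: none
Why: Partial reduction of an ester with i-Bu2AlH: at −78 °C the tetrahedral aluminium hemiacetal of the bulky tert-butyl ester persists and releases the aldehyde only on hydrolysis, so over-reduction should be limited.

Step 6
Reactants: 11 2-[(4R,6R)-2,2-dimethyl-6-nonyl-1,3-dioxan-4-yl]acetaldehyde; 12 (+)-B-allyldiisopinocampheylborane (reagent derived from (−)-α-pinene)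
Product: 14 (2R)-1-[(4S,6R)-2,2-dimethyl-6-nonyl-1,3-dioxan-4-yl]pent-4-en-2-ol, via diisopinocampheylborinate 13 (not isolated)
Conditions: 12 (1.3 equiv, pentane solution), Et2O, −78 °C; then NaOH, H2O2, 0 °C → rt
Reagents that add atoms: (+)-B-allyldiisopinocampheylborane (12), C=CCB([C@H]1C[C@H]2C[C@@H]([C@@H]1C)C2(C)C)[C@H]1C[C@H]2C[C@@H]([C@@H]1C)C2(C)C
Why: Brown allylboration: in the chair Zimmerman–Traxler transition state the reagent derived from (−)-α-pinene delivers allyl to the Re face of the aldehyde, which sets C7 as the (2R)-carbinol of 14 (anti to C9) by reagent control that overrides the weak bias of the β-oxygen.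

Step 7
Reactants: 14 (2R)-1-[(4S,6R)-2,2-dimethyl-6-nonyl-1,3-dioxan-4-yl]pent-4-en-2-ol
Product: 15 tert-butyl{[(2R)-1-[(4R,6R)-2,2-dimethyl-6-nonyl-1,3-dioxan-4-yl]pent-4-en-2-yl]oxy}dimethylsilane
Conditions: TBSCl, imidazole, DMF, rt
Reagents that add atoms: tert-butyldimethylsilyl chloride, CC(C)(C)[Si](C)(C)Cl
Why: Corey silylation of a secondary alcohol with TBSCl and imidazole is routine and leaves the acetonide and the terminal alkene untouched.

Step 8
Reactants: 15 tert-butyl{[(2R)-1-[(4R,6R)-2,2-dimethyl-6-nonyl-1,3-dioxan-4-yl]pent-4-en-2-yl]oxy}dimethylsilane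
Product: 17 (3S)-3-[(tert-butyldimethylsilyl)oxy]-4-[(4R,6R)-2,2-dimethyl-6-nonyl-1,3-dioxan-4-yl]butanal, via secondary ozonide 16 (not isolated)
Conditions: O3, CH2Cl2, −78 °C; then PPh3, −78 °C → rt
Reagents that add atoms: ozone, [O-][O+]=O
Why: Ozonolysis with reductive work-up: cycloaddition and rearrangement give the ozonide, which PPh3 reduces to the β-silyloxy aldehyde without affecting the silyl ether or the ketal.

Step 9
Reactants: 17 (3S)-3-[(tert-butyldimethylsilyl)oxy]-4-[(4R,6R)-2,2-dimethyl-6-nonyl-1,3-dioxan-4-yl]butanal; 18 allenylboronic acid pinacol ester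
Product: 20 (4S,6R)-6-[(tert-butyldimethylsilyl)oxy]-7-[(4R,6R)-2,2-dimethyl-6-nonyl-1,3-dioxan-4-yl]hept-1-yn-4-ol, via pinacol borate ester 19 (not isolated)
Conditions: 18 (1.5 equiv), (S)-TRIP [(S)-3,3′-bis(2,4,6-triisopropylphenyl)-1,1′-binaphthyl-2,2′-diyl hydrogen phosphate] (10 mol %), 4 Å molecular sieves, toluene, −20 °C; aq. NaHCO3 work-up
Reagents that add atoms: allenylboronic acid pinacol ester (18), C=C=CB1OC(C)(C)C(C)(C)O1
Why: Chiral phosphoric acid-catalysed allenylboration (asymmetric propargylation): the acid activates the boronate in a six-membered SE2′ transition state that can only give the homopropargylic regioisomer, and the (S)-acid, mirror image of the (R)-catalyst that sends such boronates to the Re face, directs attack to the Si face so that C5 is set as the (4S)-carbinol of 20 (anti to C7) under catalyst control.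

Step 10
Reactants: 20 (4S,6R)-6-[(tert-butyldimethylsilyl)oxy]-7-[(4R,6R)-2,2-dimethyl-6-nonyl-1,3-dioxan-4-yl]hept-1-yn-4-ol
Product: 21 (4S,6R)-6-[(tert-butyldimethylsilyl)oxy]-7-[(4R,6R)-2,2-dimethyl-6-nonyl-1,3-dioxan-4-yl]-1-iodohept-1-yn-4-ol
Conditions: N-iodosuccinimide (1.2 equiv), AgNO3 (10 mol %), acetone, rt, dark
Reagents that add atoms: N-iodosuccinimide, O=C1CCC(=O)N1I
Why: Silver-catalysed electrophilic iodination of a terminal alkyne: the silver acetylide formed reversibly is iodinated by N-iodosuccinimide, a reaction that tolerates free alcohols, silyl ethers and ketals.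

Step 11
Reactants: 21 (4S,6R)-6-[(tert-butyldimethylsilyl)oxy]-7-[(4R,6R)-2,2-dimethyl-6-nonyl-1,3-dioxan-4-yl]-1-iodohept-1-yn-4-ol
Product: 22 (1Z,4S,6R)-6-[(tert-butyldimethylsilyl)oxy]-7-[(4R,6R)-2,2-dimethyl-6-nonyl-1,3-dioxan-4-yl]-1-iodohept-1-en-4-ol
Conditions: 2-nitrobenzenesulfonyl hydrazide, Et3N, THF/i-PrOH, rt
Reagents that add atoms: none
Why: Diimide reduction: diimide released from the sulfonyl hydrazide transfers two hydrogens to one face of the triple bond in a concerted six-membered transition state, which gives the Z-iodoalkene, the standard cis-reduction of 1-iodoalkynes.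

Step 12
Reactants: 22 (1Z,4S,6R)-6-[(tert-butyldimethylsilyl)oxy]-7-[(4R,6R)-2,2-dimethyl-6-nonyl-1,3-dioxan-4-yl]-1-iodohept-1-en-4-ol; 23 carbon monoxide
Product: 24 (6S)-6-{(2S)-2-[(tert-butyldimethylsilyl)oxy]-3-[(4R,6R)-2,2-dimethyl-6-nonyl-1,3-dioxan-4-yl]propyl}-5,6-dihydro-2H-pyran-2-one
Conditions: CO (1 atm), Pd(PPh3)4 (5 mol %), K2CO3 (2 equiv), THF, 50 °C
Reagents that add atoms: carbon monoxide (23), [C-]#[O+]
Why: Zerovalent palladium adds to the C2–I bond with retention of the Z geometry, CO inserts into the vinyl–palladium bond, and the C5 hydroxyl, helped by K2CO3, attacks the resulting acylpalladium iodide so that the ester is released and zerovalent palladium returns to the cycle. The closest known reaction type is the palladium-catalysed carbonylative lactonisation of Z-iodoalkenols to butenolides and 5,6-dihydro-2H-pyran-2-ones. The dihydropyranone closes by a 6-exo-trig attack of O5 on the acyl carbon C1, which forms C1–C2 and C1–O5 in one operation. No stereocentre is created and C5 keeps its configuration because its C–O bond is never broken. The step needs retention of the olefin geometry and intramolecular rather than intermolecular acyl capture; the cis disposition of iodide and chain places the acyl group next to O5, the six-membered closure is fast, and C5 carries the only free hydroxyl because C7 is silylated and C9/C11 are tied up in the acetonide.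

Step 13
Reactants: 24 (6S)-6-{(2S)-2-[(tert-butyldimethylsilyl)oxy]-3-[(4R,6R)-2,2-dimethyl-6-nonyl-1,3-dioxan-4-yl]propyl}-5,6-dihydro-2H-pyran-2-one
Product: 25 (6S)-6-[(2S,4R,6R)-2,4,6-trihydroxypentadecyl]-5,6-dihydro-2H-pyran-2-one
Conditions: 48% aq. HF, MeCN, 0 °C → rt
Reagents that add atoms: none
Why: Acid-mediated global deprotection: fluoride-assisted cleavage of the silyl ether and hydrolysis of the acetonide proceed in one non-basic medium, which avoids base-triggered oxa-Michael addition of the C7 hydroxyl to C3 and opening of the lactone.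

## Compound list

1 | methyl 3-oxododecanoate | CCCCCCCCCC(=O)CC(=O)OC | starting material
2 | methyl (3R)-3-hydroxydodecanoate | CCCCCCCCC[C@@H](O)CC(=O)OC | intermediate
3 | tert-butyl acetate | CC(=O)OC(C)(C)C | starting material
4 | lithium enolate of tert-butyl acetate (lithium 1-tert-butoxyethenolate) | [Li]OC(=C)OC(C)(C)C | intermediate
5 | tert-butyl (5R)-5-hydroxy-3-oxotetradecanoate | CCCCCCCCC[C@@H](O)CC(=O)CC(=O)OC(C)(C)C | intermediate
6 | diethylboron chelate of 5 (O5-diethylboryl ether, boron coordinated to the C3 ketone) | CCCCCCCCC[C@@H](OB(CC)CC)CC(=O)CC(=O)OC(C)(C)C | intermediate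
7 | sodium 2,2-diethyl-1,3,2-dioxaborinan-2-uide of the syn-diol 8 (ate complex) | CCCCCCCCC[C@@H]1C[C@@H](O[B-](CC)(CC)O1)CC(=O)OC(C)(C)C.[Na+] | intermediate
8 | tert-butyl (3R,5R)-3,5-dihydroxytetradecanoate (syn-diol) | CCCCCCCCC[C@@H](O)C[C@@H](O)CC(=O)OC(C)(C)C | intermediate
9 | tert-butyl 2-[(4R,6R)-2,2-dimethyl-6-nonyl-1,3-dioxan-4-yl]acetate | CCCCCCCCC[C@@H]1C[C@@H](OC(C)(C)O1)CC(=O)OC(C)(C)C | intermediate
10 | aluminium hemiacetal of 11 (1-tert-butoxy-1-diisobutylaluminoxy derivative, mixture at the hemiacetal carbon) | CCCCCCCCC[C@@H]1C[C@@H](OC(C)(C)O1)CC(OC(C)(C)C)O[Al](CC(C)C)CC(C)C | intermediate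
11 | 2-[(4R,6R)-2,2-dimethyl-6-nonyl-1,3-dioxan-4-yl]acetaldehyde | CCCCCCCCC[C@@H]1C[C@@H](OC(C)(C)O1)CC=O | intermediate
12 | (+)-B-allyldiisopinocampheylborane (from (−)-α-pinene) | C=CCB([C@H]1C[C@H]2C[C@@H]([C@@H]1C)C2(C)C)[C@H]1C[C@H]2C[C@@H]([C@@H]1C)C2(C)C | starting material
13 | diisopinocampheylborinate of 14 | CCCCCCCCC[C@@H]1C[C@@H](OC(C)(C)O1)C[C@H](OB([C@H]2C[C@H]3C[C@@H]([C@@H]2C)C3(C)C)[C@H]2C[C@H]3C[C@@H]([C@@H]2C)C3(C)C)CC=C | intermediate
14 | (2R)-1-[(4S,6R)-2,2-dimethyl-6-nonyl-1,3-dioxan-4-yl]pent-4-en-2-ol | CCCCCCCCC[C@@H]1C[C@@H](OC(C)(C)O1)C[C@H](O)CC=C | intermediate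
15 | tert-butyl{[(2R)-1-[(4R,6R)-2,2-dimethyl-6-nonyl-1,3-dioxan-4-yl]pent-4-en-2-yl]oxy}dimethylsilane | CCCCCCCCC[C@@H]1C[C@@H](OC(C)(C)O1)C[C@H](O[Si](C)(C)C(C)(C)C)CC=C | intermediate
16 | secondary ozonide of 15 (3-substituted 1,2,4-trioxolane, mixture at the ring carbon) | CCCCCCCCC[C@@H]1C[C@@H](OC(C)(C)O1)C[C@H](O[Si](C)(C)C(C)(C)C)CC1OCOO1 | intermediate
17 | (3S)-3-[(tert-butyldimethylsilyl)oxy]-4-[(4R,6R)-2,2-dimethyl-6-nonyl-1,3-dioxan-4-yl]butanal | CCCCCCCCC[C@@H]1C[C@@H](OC(C)(C)O1)C[C@H](O[Si](C)(C)C(C)(C)C)CC=O | intermediate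
18 | allenylboronic acid pinacol ester [4,4,5,5-tetramethyl-2-(propa-1,2-dien-1-yl)-1,3,2-dioxaborolane] | C=C=CB1OC(C)(C)C(C)(C)O1 | starting material
19 | pinacol borate ester of 20 (O-Bpin derivative at C5) | CCCCCCCCC[C@@H]1C[C@@H](OC(C)(C)O1)C[C@H](O[Si](C)(C)C(C)(C)C)C[C@@H](OB1OC(C)(C)C(C)(C)O1)CC#C | intermediate
20 | (4S,6R)-6-[(tert-butyldimethylsilyl)oxy]-7-[(4R,6R)-2,2-dimethyl-6-nonyl-1,3-dioxan-4-yl]hept-1-yn-4-ol | CCCCCCCCC[C@@H]1C[C@@H](OC(C)(C)O1)C[C@H](O[Si](C)(C)C(C)(C)C)C[C@@H](O)CC#C | intermediate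
21 | (4S,6R)-6-[(tert-butyldimethylsilyl)oxy]-7-[(4R,6R)-2,2-dimethyl-6-nonyl-1,3-dioxan-4-yl]-1-iodohept-1-yn-4-ol | CCCCCCCCC[C@@H]1C[C@@H](OC(C)(C)O1)C[C@H](O[Si](C)(C)C(C)(C)C)C[C@@H](O)CC#CI | intermediate
22 | (1Z,4S,6R)-6-[(tert-butyldimethylsilyl)oxy]-7-[(4R,6R)-2,2-dimethyl-6-nonyl-1,3-dioxan-4-yl]-1-iodohept-1-en-4-ol | CCCCCCCCC[C@@H]1C[C@@H](OC(C)(C)O1)C[C@H](O[Si](C)(C)C(C)(C)C)C[C@@H](O)C/C=C\I | intermediate
23 | carbon monoxide | [C-]#[O+] | starting material
24 | (6S)-6-{(2S)-2-[(tert-butyldimethylsilyl)oxy]-3-[(4R,6R)-2,2-dimethyl-6-nonyl-1,3-dioxan-4-yl]propyl}-5,6-dihydro-2H-pyran-2-one | CCCCCCCCC[C@@H]1C[C@@H](OC(C)(C)O1)C[C@H](O[Si](C)(C)C(C)(C)C)C[C@@H]1CC=CC(=O)O1 | intermediate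
25 | (6S)-6-[(2S,4R,6R)-2,4,6-trihydroxypentadecyl]-5,6-dihydro-2H-pyran-2-one | CCCCCCCCC[C@@H](O)C[C@@H](O)C[C@H](O)C[C@@H]1CC=CC(=O)O1 | target

## Step count and risks

Total step count: 13. Longest linear sequence: 13 steps (1 → 25); the route is fully linear, with 3, 12, 18 and 23 entering as building blocks.

Steps most likely to fail:

Step 9. The catalyst may discriminate poorly between the two faces of a linear β-silyloxy aldehyde, since the existing C7 centre gives little help, and slow turnover could allow the aldehyde to decompose. The fallback sets out from alkene 15 and returns at alkynol 20. Epoxidation of 15 with mCPBA (NaHCO3, CH2Cl2) should give the terminal epoxide as a mixture of C5 epimers F1. Hydrolytic kinetic resolution with (R,R)-(salen)Co(OAc) (salen = N,N′-bis(3,5-di-tert-butylsalicylidene)-1,2-cyclohexanediamine dianion) and 0.55 equiv of water should consume the unwanted epimer as the 1,2-diol F3 and leave the (R)-oxirane F2. Opening of F2 at its CH2 terminus with LiC≡CH·H2NCH2CH2NH2 in DMSO gives 20, so C5 then rests on a kinetic resolution and not on a carbonyl addition.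

Step 12. The acylpalladium may be captured intermolecularly to give oligomeric esters, the C–I bond may be reduced before CO insertion, or palladium may aggregate under CO. The fallback sets out from alkynol 20 and returns at lactone 24. Double deprotonation of 20 with n-BuLi (2.2 equiv, THF, −78 °C) and carboxylation with CO2 should give the hydroxy ynoic acid F4. Semihydrogenation over Pd/CaCO3 poisoned with Pb(OAc)2 and quinoline should give the Z-hydroxy enoic acid F5, which lactonises on standing or with catalytic PPTS to 24. C1 then comes from CO2 and the cis geometry from syn hydrogenation.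

Step 11. Transfer hydrogenation may run on to the saturated iodide or stall, leaving alkyne, alkene and alkane that are hard to separate; loss of iodine is also possible. The fallback sets out from iodoalkyne 21 and returns at iodoalkenol 22. Syn-hydroboration with excess (c-C6H11)2BH (the first equivalent is taken up by the hydroxyl) places boron on the iodine-bearing carbon and should give the α-iodoalkenylborane F6. Protonolysis with acetic acid replaces boron by hydrogen with retention and frees the hydroxyl, which gives the Z-iodoalkene 22.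

## Further compounds

F1 | step 9 | tert-butyl{[1-[(4R,6R)-2,2-dimethyl-6-nonyl-1,3-dioxan-4-yl]-3-(oxiran-2-yl)propan-2-yl]oxy}dimethylsilane, (2S) at the silyloxy carbon, both epimers at the oxirane carbon | CCCCCCCCC[C@@H]1C[C@@H](OC(C)(C)O1)C[C@H](O[Si](C)(C)C(C)(C)C)CC1CO1
F2 | step 9 | tert-butyl{[(2S)-1-[(4R,6R)-2,2-dimethyl-6-nonyl-1,3-dioxan-4-yl]-3-[(2R)-oxiran-2-yl]propan-2-yl]oxy}dimethylsilane | CCCCCCCCC[C@@H]1C[C@@H](OC(C)(C)O1)C[C@H](O[Si](C)(C)C(C)(C)C)C[C@@H]1CO1
F3 | step 9 | (2S,4R)-4-[(tert-butyldimethylsilyl)oxy]-5-[(4R,6R)-2,2-dimethyl-6-nonyl-1,3-dioxan-4-yl]pentane-1,2-diol | CCCCCCCCC[C@@H]1C[C@@H](OC(C)(C)O1)C[C@H](O[Si](C)(C)C(C)(C)C)C[C@H](O)CO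
F4 | step 12 | (5S,7R)-7-[(tert-butyldimethylsilyl)oxy]-8-[(4R,6R)-2,2-dimethyl-6-nonyl-1,3-dioxan-4-yl]-5-hydroxyoct-2-ynoic acid | CCCCCCCCC[C@@H]1C[C@@H](OC(C)(C)O1)C[C@H](O[Si](C)(C)C(C)(C)C)C[C@@H](O)CC#CC(=O)O
F5 | step 12 | (2Z,5S,7R)-7-[(tert-butyldimethylsilyl)oxy]-8-[(4R,6R)-2,2-dimethyl-6-nonyl-1,3-dioxan-4-yl]-5-hydroxyoct-2-enoic acid | CCCCCCCCC[C@@H]1C[C@@H](OC(C)(C)O1)C[C@H](O[Si](C)(C)C(C)(C)C)C[C@@H](O)C/C=C\C(=O)O
F6 | step 11 | (Z)-1-iodoalkenyl(dicyclohexyl)borane from 21, with the C5 oxygen carried as its dicyclohexylborinate | CCCCCCCCC[C@@H]1C[C@@H](OC(C)(C)O1)C[C@H](O[Si](C)(C)C(C)(C)C)C[C@@H](OB(C2CCCCC2)C2CCCCC2)C/C=C(\I)B(C1CCCCC1)C1CCCCC1
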